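**Retrosynthetic overview**
1. 23 ⇒ 22 by removal of four benzyl ethers. Ring labels: A = dihydrobenzofuran without side chain, B = dihydrobenzofuran that carries the methine C3, C = benzofuran.
2. 22 ⇒ 14 + 19: the bond between the side-chain CH2 on C3 of ring B and C2 of ring C is cut together with both C–O bonds at the spiro carbon. Precursor 14 is an acyclic, achiral α-aryl vinyl ketone.
3. Enabling feature: the spiro carbon shared by the dihydrofuran rings of A and B is a ketone masked by the ortho oxygens of two identical aryl rings. The side-chain CH2 therefore lies β to a latent carbonyl (an enone terminus), and C2–H of ring C is the one C–H of that fragment open to borylation.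
4. 14 ⇒ symmetric 1,3-diarylacetone 11 (one Mannich methylenation) ⇒ bis(arylmethyl)ethene 8 ⇒ tandem double Claisen rearrangement of 6 (two molecules of 4 on linchpin 5). 19 ⇒ benzofuran 17 ⇒ acetal 16. All three arenes come from 3.
5. Ring order: furan ring of C (step 9), then both dihydrofuran rings of the spiroketal in one flask (step 12).

Key step: step 12

Assumption: the sense of induction of the rhodium/BINAP catalyst on this acceptor class cannot be derived from precedent. The route is written for the BINAP enantiomer with which the proton arrives on the face that gives (S)-ketone 20.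

Step 1
Reactants: 1 phloroglucinol; 2 isovaleryl chloride
Product: 3 phlorisovalerophenone, 3-methyl-1-(2,4,6-trihydroxyphenyl)butan-1-one
Conditions: AlCl3 (3.5 equiv), CH2Cl2/PhNO2, 0 to 40 °C; aq HCl work-up
Reagents that add atoms: none
Why: Friedel–Crafts acylation of the threefold-symmetric, strongly activated ring can give one regioisomer only, and the aluminium-chelated aryl ketone formed is deactivated against a second acylation.

Step 2
Reactants: 3 phlorisovalerophenone
Product: 4 1-[2,4-bis(benzyloxy)-6-hydroxyphenyl]-3-methylbutan-1-one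
Conditions: BnBr (2.1 equiv), K2CO3 (2.2 equiv), DMF, 25 to 50 °C
Reagents that add atoms: benzyl bromide, BrCc1ccccc1
Why: Williamson ether synthesis takes the para hydroxyl and one ortho hydroxyl, while the last ortho hydroxyl is held in a strong hydrogen bond to the ketone and stays free, which singles out the oxygen that becomes the ring oxygen of ring A and of ring B.

Step 3
Reactants: 4 1-[2,4-bis(benzyloxy)-6-hydroxyphenyl]-3-methylbutan-1-one (two molecules); 5 3-chloro-2-(chloromethyl)prop-1-ene
Product: 6 2-methylidene-1,3-bis[3,5-bis(benzyloxy)-2-(3-methylbutanoyl)phenoxy]propane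
Conditions: K2CO3 (2.4 equiv), DMF, 80 °C
Reagents that add atoms: none
Why: Double Williamson ether synthesis at elevated temperature overcomes the hydrogen bond of the remaining phenol and hangs two identical aryl units on the bis-allylic three-carbon linchpin.

Step 4
Reactants: 6 2-methylidene-1,3-bis[3,5-bis(benzyloxy)-2-(3-methylbutanoyl)phenoxy]propane
Product: 8 2-methylidene-1,3-bis[4,6-bis(benzyloxy)-2-hydroxy-3-(3-methylbutanoyl)phenyl]propane, via mono-rearranged ether 7 (not isolated)
Conditions: PhNEt2, 190 °C, argon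
Reagents that add atoms: none
Why: Tandem double aromatic Claisen rearrangement, in which each [3,3] shift can reach only the single unsubstituted ortho carbon and the first shift regenerates an allyl aryl ether for the second, forms both aryl–CH2 bonds next to the oxygens that are set free.

Step 5
Reactants: 8 2-methylidene-1,3-bis[4,6-bis(benzyloxy)-2-hydroxy-3-(3-methylbutanoyl)phenyl]propane
Product: 9 2-methylidene-1,3-bis[4,6-bis(benzyloxy)-2-(methoxymethoxy)-3-(3-methylbutanoyl)phenyl]propane
Conditions: NaH (2.5 equiv), MOMCl (2.8 equiv), DMF, 0 °C to rt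
Reagents that add atoms: chloromethyl methyl ether, COCCl
Why: O-alkylation of the sodium phenoxides (Williamson-type acetal ether formation) masks the two ring-forming oxygens by a group orthogonal to benzyl, so that the ketone made next cannot close early.

Step 6
Reactants: 9 2-methylidene-1,3-bis[4,6-bis(benzyloxy)-2-(methoxymethoxy)-3-(3-methylbutanoyl)phenyl]propane
Product: 11 1,3-bis[4,6-bis(benzyloxy)-2-(methoxymethoxy)-3-(3-methylbutanoyl)phenyl]propan-2-one, via diol 10 (not isolated)
Conditions: OsO4 (2 mol %), NaIO4 (4 equiv), 2,6-lutidine, dioxane/H2O 3:1, rt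
Reagents that add atoms: sodium periodate, [Na+].[O-]I(=O)(=O)=O; water, O
Why: Lemieux–Johnson oxidation (catalytic dihydroxylation followed by periodate glycol cleavage) converts the only alkene into the ketone at near-neutral pH, which benzyl ethers, MOM ethers and the electron-rich rings tolerate.

Step 7
Reactants: 11 1,3-bis[4,6-bis(benzyloxy)-2-(methoxymethoxy)-3-(3-methylbutanoyl)phenyl]propan-2-one
Product: 14 1,3-bis[4,6-bis(benzyloxy)-2-(methoxymethoxy)-3-(3-methylbutanoyl)phenyl]but-3-en-2-one, via Mannich base 12 (not isolated), via ammonium iodide 13 (not isolated)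
Conditions: LiN(SiMe3)2 (1.05 equiv), THF, −78 °C; Me2N=CH2 I (1.2 equiv), −78 °C to rt; MeI, rt; sat. aq NaHCO3/CH2Cl2, rt
Reagents that add atoms: N,N-dimethylmethyleneiminium iodide (Eschenmoser's salt), C=[N+](C)C.[I-]; iodomethane, CI (its methyl group stands in 13 only)
Why: Mannich reaction of the lithium enolate (formed at the central ketone, whose aryl-flanked CH2 groups are by far the most acidic) with one equivalent of the iminium salt, then exhaustive methylation and Hofmann-type E1cB elimination, puts one methylidene group on one of two equivalent positions.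

Step 8
Reactants: 3 phlorisovalerophenone; 15 bromoacetaldehyde diethyl acetal
Product: 16 1-[4-(2,2-diethoxyethoxy)-2,6-dihydroxyphenyl]-3-methylbutan-1-one
Conditions: K2CO3 (1.1 equiv), DMF, 100 °C
Reagents that add atoms: none
Why: Williamson ether synthesis with one equivalent of base goes to the para hydroxyl, the most acidic one and the only one not engaged in a hydrogen bond to the ketone, and so marks the future O1 of ring C.

Step 9
Reactants: 16 1-[4-(2,2-diethoxyethoxy)-2,6-dihydroxyphenyl]-3-methylbutan-1-one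
Product: 17 1-(4,6-dihydroxy-1-benzofuran-5-yl)-3-methylbutan-1-one
Conditions: Amberlyst-15, toluene, 110 °C, ethanol distilled off
Reagents that add atoms: none
Why: Acid-catalysed cyclodehydration of an aryloxyacetaldehyde acetal (intramolecular Friedel–Crafts alkylation by the oxocarbenium ion, then loss of ethanol to aromatise) closes the furan ring, and because the two ortho carbons are equivalent only the 4,6-dihydroxy-5-acyl isomer can arise.

Step 10
Reactants: 17 1-(4,6-dihydroxy-1-benzofuran-5-yl)-3-methylbutan-1-one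
Product: 18 1-[4,6-bis(methoxymethoxy)-1-benzofuran-5-yl]-3-methylbutan-1-one
Conditions: NaH (2.5 equiv), MOMCl (3 equiv), DMF, 0 °C to rt
Reagents that add atoms: chloromethyl methyl ether, COCCl
Why: Williamson-type O-alkylation of both sodium phenoxides gives acetal ethers that carry no aryl C–H open to borylation and that, being ortho to the acyl group, fall off under the mild acid of step 12.

Step 11
Reactants: 18 1-[4,6-bis(methoxymethoxy)-1-benzofuran-5-yl]-3-methylbutan-1-one
Product: 19 1-[4,6-bis(methoxymethoxy)-2-(4,4,5,5-tetramethyl-1,3,2-dioxaborolan-2-yl)-1-benzofuran-5-yl]-3-methylbutan-1-one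
Conditions: [Ir(OMe)(cod)]2 (1.5 mol %), dtbpy (3 mol %), B2pin2 (1.0 equiv), MTBE, rt
Reagents that add atoms: bis(pinacolato)diboron, CC1(C)OB(OC1(C)C)B1OC(C)(C)C(C)(C)O1
Why: Iridium-catalysed aromatic C–H borylation is governed by C–H acidity and steric access and should therefore take C2–H of the furan ring, since C7–H is flanked by two oxygen substituents and C3–H lies next to the C4 ether, while ketone and acetal groups are tolerated.

Step 12
Reactants: 14 1,3-bis[4,6-bis(benzyloxy)-2-(methoxymethoxy)-3-(3-methylbutanoyl)phenyl]but-3-en-2-one; 19 benzofuran-2-boronate (1.5 equiv)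
Product: 22 (2R,3S)-4,4',6,6'-tetrakis(benzyloxy)-3-{[4,6-dihydroxy-5-(3-methylbutanoyl)-1-benzofuran-2-yl]methyl}-7,7'-bis(3-methylbutanoyl)-3H,3'H-2,2'-spirobi[1-benzofuran], via (S)-ketone 20 (not isolated), via keto tetraphenol 21 (not isolated)
Conditions: [RhCl(C2H4)2]2 (2.5 mol %), BINAP (5.5 mol %; enantiomer chosen for the drawn configuration of 20), KOH (0.3 equiv), dioxane/H2O 10:1, 30 °C; then, without isolation, CH2Cl2, NaHSO4·SiO2, rt
Reagents that add atoms: none
Why: Proposed new method: boron-to-rhodium transmetalation of 19 gives a benzofuran-2-yl complex of monovalent rhodium, which adds across the vinyl ketone of 14 so that the heteroaryl group bonds to the unsubstituted CH2 terminus and an oxa-π-allyl rhodium enolate results, and water protonates this enolate at carbon and returns the hydroxo-rhodium catalyst. The closest known reaction type is the Hayashi–Miyaura 1,4-addition coupled to enantioselective protonation, established for α-substituted acrylates and dehydroamino esters; new here are the α-aryl vinyl ketone acceptor, the 2-heteroaryl boronate and the direct ketalisation. The methine centre (S) is set in the protonation, where the diphosphine blocks one face of the rhodium-bound enolate. The solid acid then removes the four MOM groups (21), one freed phenol adds to the ketone (5-exo-trig) to a hemiketal, water is lost to a cyclic oxocarbenium ion and the second phenol closes the other dihydrofuran ring (5-exo-trig). The spiro centre (R) is set by the methine centre under reversible closure, since the isomer that holds the side chain cis to the small ring-A oxygen and trans to the ring-A CH2 should be the more stable one. The step needs site selectivity on ring C (fixed by boron), 1,4- over 1,2-addition (the three aryl ketones are doubly ortho-substituted and unconjugated), the right phenol oxygen in each closure (the other ortho oxygen stays benzylated) and configurational survival of 20 (its twisted, doubly ortho-substituted aryl group stabilises an enolate poorly and 20 is ketalised at once).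

Step 13
Reactants: 22 (2R,3S)-spiroketal tetrabenzyl ether
Product: 23 target, (2R,3S)-3-{[4,6-dihydroxy-5-(3-methylbutanoyl)-1-benzofuran-2-yl]methyl}-4,4',6,6'-tetrahydroxy-7,7'-bis(3-methylbutanoyl)-3H,3'H-2,2'-spirobi[1-benzofuran]
Conditions: H2 (1 atm), Pd/C (10 %), EtOAc/EtOH, rt
Reagents that add atoms: none
Why: Catalytic hydrogenolysis of the four benzyl aryl ethers runs under neutral conditions that should leave the ketal, the hydrogen-bonded aryl ketones and the 2-substituted benzofuran untouched, so that neither stereocentre meets acid or base.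

**Compound list**
1 | phloroglucinol | Oc1cc(O)cc(O)c1 | starting material
2 | isovaleryl chloride | CC(C)CC(=O)Cl | starting material
3 | phlorisovalerophenone | CC(C)CC(=O)c1c(O)cc(O)cc1O | intermediate
4 | 1-[2,4-bis(benzyloxy)-6-hydroxyphenyl]-3-methylbutan-1-one | CC(C)CC(=O)c1c(O)cc(OCc2ccccc2)cc1OCc1ccccc1 | intermediate
5 | 3-chloro-2-(chloromethyl)prop-1-ene | C=C(CCl)CCl | starting material
6 | 2-methylidene-1,3-bis[3,5-bis(benzyloxy)-2-(3-methylbutanoyl)phenoxy]propane | C=C(COc1cc(OCc2ccccc2)cc(OCc2ccccc2)c1C(=O)CC(C)C)COc1cc(OCc2ccccc2)cc(OCc2ccccc2)c1C(=O)CC(C)C | intermediate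
7 | mono-rearranged ether (one arylmethyl arm, one aryloxymethyl arm on the methylidene carbon) | C=C(Cc1c(O)c(C(=O)CC(C)C)c(OCc2ccccc2)cc1OCc1ccccc1)COc1cc(OCc2ccccc2)cc(OCc2ccccc2)c1C(=O)CC(C)C | intermediate
8 | 2-methylidene-1,3-bis[4,6-bis(benzyloxy)-2-hydroxy-3-(3-methylbutanoyl)phenyl]propane | C=C(Cc1c(O)c(C(=O)CC(C)C)c(OCc2ccccc2)cc1OCc1ccccc1)Cc1c(O)c(C(=O)CC(C)C)c(OCc2ccccc2)cc1OCc1ccccc1 | intermediate
9 | bis-MOM ether of 8 | C=C(Cc1c(OCOC)c(C(=O)CC(C)C)c(OCc2ccccc2)cc1OCc1ccccc1)Cc1c(OCOC)c(C(=O)CC(C)C)c(OCc2ccccc2)cc1OCc1ccccc1 | intermediate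
10 | 2,2-bis(arylmethyl)ethane-1,2-diol from 9 (achiral) | OCC(O)(Cc1c(OCOC)c(C(=O)CC(C)C)c(OCc2ccccc2)cc1OCc1ccccc1)Cc1c(OCOC)c(C(=O)CC(C)C)c(OCc2ccccc2)cc1OCc1ccccc1 | intermediate
11 | 1,3-bis[4,6-bis(benzyloxy)-2-(methoxymethoxy)-3-(3-methylbutanoyl)phenyl]propan-2-one | O=C(Cc1c(OCOC)c(C(=O)CC(C)C)c(OCc2ccccc2)cc1OCc1ccccc1)Cc1c(OCOC)c(C(=O)CC(C)C)c(OCc2ccccc2)cc1OCc1ccccc1 | intermediate
12 | racemic Mannich base, 4-(dimethylamino)-1,3-diarylbutan-2-one | CN(C)CC(C(=O)Cc1c(OCOC)c(C(=O)CC(C)C)c(OCc2ccccc2)cc1OCc1ccccc1)c1c(OCOC)c(C(=O)CC(C)C)c(OCc2ccccc2)cc1OCc1ccccc1 | intermediate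
13 | racemic trimethylammonium iodide of 12 | C[N+](C)(C)CC(C(=O)Cc1c(OCOC)c(C(=O)CC(C)C)c(OCc2ccccc2)cc1OCc1ccccc1)c1c(OCOC)c(C(=O)CC(C)C)c(OCc2ccccc2)cc1OCc1ccccc1.[I-] | intermediate
14 | 1,3-bis[4,6-bis(benzyloxy)-2-(methoxymethoxy)-3-(3-methylbutanoyl)phenyl]but-3-en-2-one | C=C(C(=O)Cc1c(OCOC)c(C(=O)CC(C)C)c(OCc2ccccc2)cc1OCc1ccccc1)c1c(OCOC)c(C(=O)CC(C)C)c(OCc2ccccc2)cc1OCc1ccccc1 | intermediate
15 | bromoacetaldehyde diethyl acetal | CCOC(CBr)OCC | starting material
16 | 1-[4-(2,2-diethoxyethoxy)-2,6-dihydroxyphenyl]-3-methylbutan-1-one | CC(C)CC(=O)c1c(O)cc(OCC(OCC)OCC)cc1O | intermediate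
17 | 1-(4,6-dihydroxy-1-benzofuran-5-yl)-3-methylbutan-1-one | CC(C)CC(=O)c1c(O)cc2occc2c1O | intermediate
18 | 1-[4,6-bis(methoxymethoxy)-1-benzofuran-5-yl]-3-methylbutan-1-one | CC(C)CC(=O)c1c(OCOC)cc2occc2c1OCOC | intermediate
19 | 2-pinacolboronate of 18 | CC(C)CC(=O)c1c(OCOC)cc2oc(B3OC(C)(C)C(C)(C)O3)cc2c1OCOC | intermediate
20 | (3S)-1,3-bis[4,6-bis(benzyloxy)-2-(methoxymethoxy)-3-(3-methylbutanoyl)phenyl]-4-[4,6-bis(methoxymethoxy)-5-(3-methylbutanoyl)-1-benzofuran-2-yl]butan-2-one | O=C(Cc1c(OCOC)c(C(=O)CC(C)C)c(OCc2ccccc2)cc1OCc1ccccc1)[C@@H](Cc1cc2c(OCOC)c(C(=O)CC(C)C)c(OCOC)cc2o1)c1c(OCOC)c(C(=O)CC(C)C)c(OCc2ccccc2)cc1OCc1ccccc1 | intermediate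
21 | (3S)-1,3-bis[4,6-bis(benzyloxy)-2-hydroxy-3-(3-methylbutanoyl)phenyl]-4-[4,6-dihydroxy-5-(3-methylbutanoyl)-1-benzofuran-2-yl]butan-2-one | O=C(Cc1c(O)c(C(=O)CC(C)C)c(OCc2ccccc2)cc1OCc1ccccc1)[C@@H](Cc1cc2c(O)c(C(=O)CC(C)C)c(O)cc2o1)c1c(O)c(C(=O)CC(C)C)c(OCc2ccccc2)cc1OCc1ccccc1 | intermediate
22 | (2R,3S)-spiroketal tetrabenzyl ether | CC(C)CC(=O)c1c(OCc3ccccc3)cc(OCc3ccccc3)c2c1O[C@]1(C2)Oc2c(C(=O)CC(C)C)c(OCc3ccccc3)cc(OCc3ccccc3)c2[C@@H]1Cc1cc2c(O)c(C(=O)CC(C)C)c(O)cc2o1 | intermediate
23 | CNP0169640.1, (2R,3S) | CC(C)CC(=O)c1c(O)cc(O)c2c1O[C@]1(C2)Oc2c(C(=O)CC(C)C)c(O)cc(O)c2[C@@H]1Cc1cc2c(O)c(C(=O)CC(C)C)c(O)cc2o1 | target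

**Totals**
Total step count: 13. Longest linear sequence: 9 steps (1 to 7, 12, 13).

**Steps most likely to fail**

Step 12.
- Possible failures:
  - The enolate may be protonated outside the chiral pocket, by hydrolysis to the free enol.
  - The α-aryl ketone may enolise before it is ketalised.
  - The boronate may suffer protodeboronation.
  - The hemiketal may dehydrate to a 2,3-disubstituted benzofuran instead of undergoing the second ring closure.
- Fallback, from 14 and 19, back at 22: the bond-forming event is kept and asymmetric induction is given up.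
- The known racemic Hayashi–Miyaura addition with achiral [Rh(OH)(cod)]2 in aqueous dioxane gives 20 together with its antipode, (R)-ketone F1.
- NaHSO4·SiO2 carries both through 21 and (R)-keto tetraphenol F2 to 22 and its mirror image, (2S,3R)-spiroketal F3. The relative configuration comes from the same equilibration.
- The enantiomers are separated by preparative chromatography on a cellulose-carbamate chiral stationary phase, and the (2R,3S) fraction is 22.

Step 9.
- Possible failures: acid-induced loss of the acyl group (retro-Friedel–Crafts), intermolecular acetal exchange of the free phenols with oligomerisation, and, one step earlier, incomplete discrimination of the three hydroxyls by the sluggish bromoacetal.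
- Fallback, from 3, back at 18: the furan carbons come from an allyl group instead of an acetal.
- Para-O-allylation of 3 (allyl bromide, K2CO3, acetone) gives allyl ether F4.
- NaH/MOMCl gives bis-MOM allyl ether F5.
- Aromatic Claisen rearrangement (PhNEt2, 190 °C, both ortho carbons equivalent) gives C-allyl phenol F6, whose only free hydroxyl is the one that must become O1.
- Lemieux–Johnson cleavage (OsO4 cat., NaIO4) gives the arylacetaldehyde in its ring-closed form, lactol F7.
- MsCl/Et3N dehydrates the lactol to 18 without touching the MOM groups.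

Step 7.
- Possible failures: a second aminomethylation at the other benzylic CH2, and polymerisation or hetero-Diels–Alder dimerisation of the vinyl ketone during isolation and storage.
- Fallback, from 11, back at 20: the sequence is stopped at ammonium iodide 13, which is precipitated and washed as a salt.
- 13 is then charged directly into the rhodium stage of step 12 together with K3PO4 (1.2 equiv).
- The base releases 14 slowly by E1cB elimination in the presence of the heteroaryl-rhodium species, the classical use of a Mannich salt as a vinyl ketone surrogate, so the free enone never accumulates.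
- New compounds on this path: none F0.

**Further compounds**
F1 | step 12 | (3R)-antipode of ketone 20 | O=C(Cc1c(OCOC)c(C(=O)CC(C)C)c(OCc2ccccc2)cc1OCc1ccccc1)[C@H](Cc1cc2c(OCOC)c(C(=O)CC(C)C)c(OCOC)cc2o1)c1c(OCOC)c(C(=O)CC(C)C)c(OCc2ccccc2)cc1OCc1ccccc1
F2 | step 12 | (3R)-antipode of keto tetraphenol 21 | O=C(Cc1c(O)c(C(=O)CC(C)C)c(OCc2ccccc2)cc1OCc1ccccc1)[C@H](Cc1cc2c(O)c(C(=O)CC(C)C)c(O)cc2o1)c1c(O)c(C(=O)CC(C)C)c(OCc2ccccc2)cc1OCc1ccccc1
F3 | step 12 | (2S,3R)-antipode of spiroketal 22 | CC(C)CC(=O)c1c(OCc3ccccc3)cc(OCc3ccccc3)c2c1O[C@@]1(C2)Oc2c(C(=O)CC(C)C)c(OCc3ccccc3)cc(OCc3ccccc3)c2[C@H]1Cc1cc2c(O)c(C(=O)CC(C)C)c(O)cc2o1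
F4 | step 9 | 1-[2,6-dihydroxy-4-(prop-2-en-1-yloxy)phenyl]-3-methylbutan-1-one | CC(C)CC(=O)c1c(O)cc(OCC=C)cc1O
F5 | step 9 | 1-[2,6-bis(methoxymethoxy)-4-(prop-2-en-1-yloxy)phenyl]-3-methylbutan-1-one | CC(C)CC(=O)c1c(OCOC)cc(OCC=C)cc1OCOC
F6 | step 9 | 1-[4-hydroxy-2,6-bis(methoxymethoxy)-3-(prop-2-en-1-yl)phenyl]-3-methylbutan-1-one | CC(C)CC(=O)c1c(OCOC)cc(O)c(CC=C)c1OCOC
F7 | step 9 | racemic lactol, 1-[2-hydroxy-4,6-bis(methoxymethoxy)-2,3-dihydro-1-benzofuran-5-yl]-3-methylbutan-1-one | CC(C)CC(=O)c1c(OCOC)cc2OC(O)Cc2c1OCOC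
F0 | step 7 | none | none
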